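**Retrosynthetic overview**

1. Locants: C1 = C–OH, C2 = ArCH on C1, O3, C4 = CH2, C5 = ring-fusion CH (ring A: C1, C2, O3, C4, C5); C6 = second ArCH, O7, C8 = second CH2 (ring B: C1, C8, O7, C6, C5). Last disconnections: the two O-benzyl groups, then the C6–H bond (hydride to the ring B oxocarbenium ion from the convex face puts the C6 aryl endo), leading back to a bicyclic α-hydroxy lactone with C8 as carbonyl.
2. Key disconnection: C1–C2 of ring A is traced back to the O–C2 bond of a cyclic arylidene acetal. Ring A is not closed as a five-membered ring; it comes from the six-membered 1,3-dioxane (C1, its oxygen, C2, O3, C4, C5) by a 1,2 shift of C2 from that oxygen to C1, which pushes the oxygen out of the ring as the tertiary OH.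
3. Enabling feature: C1 is a tertiary carbinol between the oxygen-bearing C2 and C8. Its oxygen and the C4 oxygen are a 1,3-diol pair, so C1–O, C2, O3, C4, C5 can be a six-ring acetal, and a C8 carbonyl makes C1 enolisable. The O3–C4–C5 tether forces the cis ring fusion.
4. The acetal comes from a diol lactone and O-benzylvanillin; the diol lactone comes from dimethyl (S)-malate and the same aldehyde by a dianion aldol. The four malate carbons become C8–C1–C5–C4; the malate carbinol centre relays its configuration to C5, is made planar in the key step and is rebuilt there.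
5. Ring order: lactone ring B (step 1), 1,3-dioxane (step 3), ring A by ring contraction (step 4), then ring B is opened (step 5) and closed again as the ether with C6 set anew (steps 6 and 7).

Key step: step 4

Remark: Ar = 4-(benzyloxy)-3-methoxyphenyl in all protected compounds.
Remark: C6 is drawn, up to the triol, as the expected major epimer (aryl trans to the C5 substituent); the route does not depend on it, because C6 is made planar in step 6 and set in step 7, so a C6 epimer from step 1 can be carried along and converges there.
Remark: the C5 epimer from step 1 is a diastereomer only while the malate centre C1 is intact, so it has to be removed before step 4.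

**Step 1**
Reactants: 1 dimethyl (S)-malate; 2 4-(benzyloxy)-3-methoxybenzaldehyde
Product: 5 (2S,3S,4S)-2-[4-(benzyloxy)-3-methoxyphenyl]-4-hydroxy-5-oxooxolane-3-carboxylic acid, via aldol diester 3 (not isolated), via hydroxy diacid 4 (not isolated)
Conditions: LiN(SiMe3)2 (2.2 equiv), THF, −78 to −20 °C; 2, −78 °C; then LiOH, H2O, 0 °C to rt; then 2 M HCl to pH 1, rt
Reagents that add atoms: lithium hydroxide, [Li+].[OH-] (oxygen of the carboxyl group)
Why: Fráter–Seebach aldol addition of the chelated dilithium dianion of the malate, in which the aldehyde enters C5 anti to the C1 oxygen (1,2-induction in the rigid lithium chelate); hydrolysis and acidification funnel open and lactonised aldol products into the one γ-lactone acid, because only the C8 carboxyl can form a five-membered lactone with the benzylic hydroxyl.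

**Step 2**
Reactants: 5 hydroxy lactone acid
Product: 6 (3S,4S,5S)-5-[4-(benzyloxy)-3-methoxyphenyl]-3-hydroxy-4-(hydroxymethyl)oxolan-2-one
Conditions: BH3·SMe2 (excess), THF, 0 °C to rt; MeOH, then aqueous work-up
Reagents that add atoms: none
Why: Chemoselective borane reduction of a carboxylic acid (through its acyloxyborane) in the presence of a γ-lactone; no stereocentre is touched.

**Step 3**
Reactants: 6 diol lactone; 2 4-(benzyloxy)-3-methoxybenzaldehyde
Product: 7 arylidene acetal of 6 (2-aryl-1,3-dioxane built from the C1 oxygen, C2, O3, C4, C5, C1 and trans-fused to the γ-lactone; acetal aryl equatorial)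
Conditions: 2 (1.2 equiv), CSA (5 mol%), benzene, reflux, azeotropic removal of water
Reagents that add atoms: none
Why: Acid-catalysed acetalisation of the 1,3-diol (C1–OH and C4–OH) under thermodynamic control should place the acetal aryl equatorial; the configuration at the acetal carbon and at C1 is immaterial for step 4.

**Step 4**
Reactants: 7 arylidene acetal lactone
Product: 10 (1R,2R,5R,6S)-2,6-bis[4-(benzyloxy)-3-methoxyphenyl]-1-hydroxy-3,7-dioxabicyclo[3.3.0]octan-8-one, via ketene silyl acetal 8 (not isolated), via rearranged silyl ether 9 (not isolated)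
Conditions: KN(SiMe3)2 (1.2 equiv), Me3SiCl, THF, −78 °C; solvent exchange to CH2Cl2; Me3SiOTf (0.2 equiv), −78 to −40 °C; then 1 M HCl, THF, 0 °C
Reagents that add atoms: none
Why: Proposed new method: enolisation/O-silylation gives ketene silyl acetal 8, in which catalytic Me3SiOTf should ionise the arylidene acetal at the bond between C2 and the enol oxygen; the resulting pair of a tethered (E)-oxocarbenium ion (C2=O3) and a bis-silyl enediol recombines at carbon, so that C2 migrates from the C1 oxygen to C1 (1,2 O-to-C shift), the lactone carbonyl returns, Me3SiOTf is regenerated and the six-membered 1,3-dioxane has contracted to ring A. The closest known reaction types are the Lewis acid ring contraction of 4,5-dihydro-1,3-dioxepines to 3-formyltetrahydrofurans and the Petasis–Ferrier rearrangement (enol acetal to oxocarbenium/enolate pair to C–C bond), the Mukaiyama aldol addition of ketene silyl acetals to acetals, and, for the net result, the acetal [1,2]-Wittig rearrangement; new is that the departing acetal oxygen sits on the nucleophilic carbon itself. Ring A closes in the 5-(enolexo)-endo-trig mode, as in those rearrangements. C1 is fixed by the O3–C4 tether, which can bring C2 only to the face of the planar ketene acetal on which C4 stands (cis fusion, OH cis to H5), and C2 by the (E)-geometry of the oxocarbenium ion in an open-book transition state that leaves only H2 under ring B and places the aryl group on the convex face, cis to OH. Since the acetal carbon and C1 both become planar on the way, every epimer of 7 at these two centres should converge on 10. The step needs C–C closure to win over unproductive ionisation at C2–O3 and over return of the enol oxygen; both of these are reversible whereas the carbon–carbon bond is not, and the low temperature with substoichiometric acid should spare the benzylic lactone C–O bond.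

**Step 5**
Reactants: 10 bicyclic hydroxy lactone
Product: 11 triol: 2-aryl-4-[aryl(hydroxy)methyl]-3-(hydroxymethyl)oxolan-3-ol (C2 aryl cis to the ring OH; CH2OH and the carbinol side chain cis)
Conditions: LiAlH4, THF, 0 °C to rt; aqueous NaOH work-up
Reagents that add atoms: none
Why: Lithium aluminium hydride reduction of the lactone to the diol opens ring B and brings C8 to the CH2 level; no stereocentre is changed.

**Step 6**
Reactants: 11 triol
Product: 13 cyclic hemiketal (6-hydroxy derivative of the protected furofuran; both anomers), via hydroxy ketone 12 (not isolated)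
Conditions: activated MnO2 (excess), CH2Cl2, rt
Reagents that add atoms: none
Why: MnO2 oxidises only the electron-rich benzylic secondary alcohol, and the γ-hydroxy ketone should close at once (5-exo-trig addition of the C8 hydroxyl to the ketone) to the cis-fused hemiketal, which erases the C6 stereocentre and shields the β-hydroxy ketone from retro-aldol cleavage.

**Step 7**
Reactants: 13 cyclic hemiketal
Product: 14 (1S,2R,5R,6R)-2,6-bis[4-(benzyloxy)-3-methoxyphenyl]-3,7-dioxabicyclo[3.3.0]octan-1-ol
Conditions: Et3SiH (3 equiv), BF3·OEt2, CH2Cl2, −78 to −40 °C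
Reagents that add atoms: none
Why: Ionic hydrogenation of the hemiketal: BF3 generates the aryl-stabilised cyclic oxocarbenium ion and Et3SiH should deliver hydride to C6 from the convex face of the cis-fused bicycle, which leaves the C6 aryl on the concave face (endo) as required.

**Step 8**
Reactants: 14 dibenzyl ether
Product: 15 (1S,2R,5R,6R)-2,6-bis(4-hydroxy-3-methoxyphenyl)-3,7-dioxabicyclo[3.3.0]octan-1-ol (target; C2 aryl exo, C6 aryl endo)
Conditions: H2 (1 atm), 10% Pd/C, EtOAc–MeOH, rt, stopped at full conversion
Reagents that add atoms: none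
Why: Hydrogenolysis of the two aryl benzyl ethers over Pd/C, which should be much faster than cleavage of the secondary benzylic ring ethers; no stereocentre is affected.

**Compound list**

1 | dimethyl (S)-malate | COC(=O)C[C@H](O)C(=O)OC | starting material
2 | 4-(benzyloxy)-3-methoxybenzaldehyde | COc1cc(C=O)ccc1OCc1ccccc1 | starting material
3 | aldol diester, dimethyl (2S,3R)-2-hydroxy-3-{(S)-[4-(benzyloxy)-3-methoxyphenyl](hydroxy)methyl}butanedioate (formed in the flask) | COC(=O)[C@@H](O)[C@@H]([C@H](O)c1ccc(OCc2ccccc2)c(OC)c1)C(=O)OC | intermediate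
4 | hydroxy diacid, (2S,3R)-2-hydroxy-3-{(S)-[4-(benzyloxy)-3-methoxyphenyl](hydroxy)methyl}butanedioic acid (formed in the flask) | OC(=O)[C@@H](O)[C@@H]([C@H](O)c1ccc(OCc2ccccc2)c(OC)c1)C(=O)O | intermediate
5 | (2S,3S,4S)-2-[4-(benzyloxy)-3-methoxyphenyl]-4-hydroxy-5-oxooxolane-3-carboxylic acid | O=C1O[C@H](c2ccc(OCc3ccccc3)c(OC)c2)[C@@H](C(=O)O)[C@@H]1O | intermediate
6 | (3S,4S,5S)-5-[4-(benzyloxy)-3-methoxyphenyl]-3-hydroxy-4-(hydroxymethyl)oxolan-2-one | O=C1O[C@H](c2ccc(OCc3ccccc3)c(OC)c2)[C@@H](CO)[C@@H]1O | intermediate
7 | arylidene acetal of 6 (trans-fused 2-aryl-1,3-dioxane on the γ-lactone, acetal aryl equatorial) | O=C1O[C@H](c3ccc(OCc4ccccc4)c(OC)c3)[C@H]2CO[C@H](c5ccc(OCc6ccccc6)c(OC)c5)O[C@H]12 | intermediate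
8 | ketene silyl acetal of 7 (formed in the flask) | C[Si](C)(C)OC1=C2O[C@@H](c3ccc(OCc4ccccc4)c(OC)c3)OC[C@@H]2[C@@H](c5ccc(OCc6ccccc6)c(OC)c5)O1 | intermediate
9 | trimethylsilyl ether of 10 (formed in the flask) | O=C1O[C@H](c3ccc(OCc4ccccc4)c(OC)c3)[C@H]2CO[C@H](c5ccc(OCc6ccccc6)c(OC)c5)[C@@]12O[Si](C)(C)C | intermediate
10 | (1R,2R,5R,6S)-2,6-bis[4-(benzyloxy)-3-methoxyphenyl]-1-hydroxy-3,7-dioxabicyclo[3.3.0]octan-8-one | O=C1O[C@H](c3ccc(OCc4ccccc4)c(OC)c3)[C@H]2CO[C@H](c5ccc(OCc6ccccc6)c(OC)c5)[C@@]12O | intermediate
11 | triol, 2-aryl-4-[aryl(hydroxy)methyl]-3-(hydroxymethyl)oxolan-3-ol | OC[C@]1(O)[C@@H](c2ccc(OCc3ccccc3)c(OC)c2)OC[C@@H]1[C@H](O)c1ccc(OCc2ccccc2)c(OC)c1 | intermediate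
12 | hydroxy ketone, 4-aroyl-2-aryl-3-(hydroxymethyl)oxolan-3-ol (formed in the flask) | OC[C@]1(O)[C@@H](c2ccc(OCc3ccccc3)c(OC)c2)OC[C@@H]1C(=O)c1ccc(OCc2ccccc2)c(OC)c1 | intermediate
13 | cyclic hemiketal, 2,6-diaryl-3,7-dioxabicyclo[3.3.0]octane-1,6-diol (both anomers at C6) | COc1cc([C@H]2OC[C@@H]3C(O)(c4ccc(OCc5ccccc5)c(OC)c4)OC[C@]23O)ccc1OCc1ccccc1 | intermediate
14 | (1S,2R,5R,6R)-2,6-bis[4-(benzyloxy)-3-methoxyphenyl]-3,7-dioxabicyclo[3.3.0]octan-1-ol | COc1cc([C@H]2OC[C@@H]3[C@H](c4ccc(OCc5ccccc5)c(OC)c4)OC[C@]23O)ccc1OCc1ccccc1 | intermediate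
15 | (1S,2R,5R,6R)-2,6-bis(4-hydroxy-3-methoxyphenyl)-3,7-dioxabicyclo[3.3.0]octan-1-ol | COc1cc([C@H]2OC[C@@H]3[C@H](c4ccc(O)c(OC)c4)OC[C@]23O)ccc1O | target

**Totals**

Total step count: 8. Longest linear sequence: 8 steps (1 to 15; aldehyde 2 enters in steps 1 and 3).

**Steps most likely to fail**

Step 4 (proposed new method). The acetal may ionise on the C2–O3 side only, or the silyl group of 8 may return to oxygen before the C–C bond forms, so that the aldehyde is lost on work-up (net deprotection to 6). The fallback uses known chemistry, an intramolecular Mukaiyama aldol addition of a ketene silyl acetal to a tethered acyclic acetal; methoxide is then the only leaving group and the C1 oxygen is a spectator silyl ether. It sets out from 6 and 2. Aldehyde 2 would be converted into its dimethyl acetal F1 (HC(OMe)3, cat. TsOH, MeOH). F1, activated with Me3SiOTf/2,4,6-collidine, would be taken up by the primary hydroxyl of 6 to give the mixed methyl acetal F2. Double silylation (KN(SiMe3)2 2.2 equiv, Me3SiCl, THF, −78 °C) would give the silyl ether/ketene silyl acetal F3, and catalytic Me3SiOTf in CH2Cl2 at −78 °C should close ring A through the same tethered (E)-oxocarbenium ion. The fallback comes back to the route at 9, which is hydrolysed to 10 as in step 4.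

Step 7. The open keto form 12 may undergo retro-aldol cleavage of the C1–C5 bond under the Lewis acid, the C6–O7 bond of the product may ionise again and take up a second hydride (ring opening), or hydride may attack the concave face. The fallback sets out from 13. Dehydration (MsCl, Et3N, CH2Cl2, 0 °C) would give the cyclic enol ether F4 (C5=C6). Hydroxyl-directed hydrogenation (H2, [Ir(cod)(PCy3)(py)]PF6, CH2Cl2) should follow: the C1 hydroxyl on the convex face binds the cationic iridium catalyst, H2 adds to C5 and C6 from that face, the cis fusion is restored and the C6 aryl is left endo. The fallback comes back at 14.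

Step 1. Face selectivity at C5 of the dianion may be incomplete and the aldolate may undergo retro-aldol during the basic hydrolysis; this lowers the yield and, if the C5 epimer is not removed, the enantiomeric purity after step 4. The fallback sets out from 1 and 2. Malate 1 would be converted (LiN(SiMe3)2 2.2 equiv, Me3SiCl, THF, −78 °C) into the O-silylated ketene silyl acetal F5. Mukaiyama aldol addition to 2 (BF3·OEt2, CH2Cl2, −78 °C; open transition state, no basic aldolate) would give the silyl ether F6, and mild acid then gives 3 as an isolated compound, where C5 epimers can be separated. The fallback comes back at 3, which is hydrolysed and lactonised to 5 as in step 1.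

Further compounds
F1 | step 4 | 4-(benzyloxy)-3-methoxybenzaldehyde dimethyl acetal | COC(OC)c1ccc(OCc2ccccc2)c(OC)c1
F2 | step 4 | mixed methyl acetal at the primary oxygen of 6 (both acetal epimers) | O=C1O[C@H](c2ccc(OCc3ccccc3)c(OC)c2)[C@@H](COC(OC)c2ccc(OCc3ccccc3)c(OC)c2)[C@@H]1O
F3 | step 4 | silyl ether and ketene silyl acetal of F2 | C[Si](C)(C)OC1=C(O[Si](C)(C)C)[C@H](COC(OC)c2ccc(OCc3ccccc3)c(OC)c2)[C@@H](c2ccc(OCc3ccccc3)c(OC)c2)O1
F4 | step 7 | cyclic enol ether of 13 (C5=C6) | COc1cc([C@H]2OCC3=C(c4ccc(OCc5ccccc5)c(OC)c4)OC[C@]23O)ccc1OCc1ccccc1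
F5 | step 1 | methyl (2S)-4-methoxy-2,4-bis(trimethylsilyloxy)but-3-enoate | COC(=O)[C@@H](O[Si](C)(C)C)C=C(OC)O[Si](C)(C)C
F6 | step 1 | trimethylsilyl ether (at the malate oxygen) of 3 | COC(=O)[C@@H](O[Si](C)(C)C)[C@@H]([C@H](O)c1ccc(OCc2ccccc2)c(OC)c1)C(=O)OC
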